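The route cuts two neighbouring bonds of ring B (the 7-hydroxycoumarin half): C5–CH3 and C4a–C4. They sit on adjacent carbons, and C4a lies next to oxygen-bearing C8a. This is the pattern left by nucleophile/electrophile addition across a 3-alkoxybenzyne. One flask therefore turns a fluorobiaryl into the fully substituted ring B: lithiation beside fluorine, LiF loss, methyllithium addition at C5 and CO2 capture at C4a. The precursor is a biphenyl. Its ring B carries F at C5, H at C4a and isopropyl ethers at C7 and C8a. Its ring A is a symmetric 2,6-dimethoxy-4-methylphenyl group. Both pyranones are closed together at the end.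

Key step: step 4

Assumption: the target SMILES gives no descriptor for the hindered C6–C8' axis, so the racemate is made; the axis first becomes stereogenic in step 6.
Numbering: coumarin locants are used in the comments. Unprimed locants are the 7-hydroxy half (ring B, pyranone B) and primed locants are the 7'-methoxy half (ring A, pyranone A).
Design note: ring A is taken to an ester, not a ketone, so one reagent closes both pyranones and supplies both C4 methoxy groups. The benzyl group goes on only after the last Lewis-acid step.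

Step 1
Reactants: 1 5-fluororesorcinol; 2 2-bromopropane
Product: 3 1-fluoro-3,5-di(propan-2-yloxy)benzene
Conditions: 2 (3 equiv), K2CO3, DMF, 70 °C
Reagents that add atoms: 2-bromopropane, CC(C)Br
Why: Williamson ether synthesis on both phenoxides of a symmetric diol needs no selectivity, and isopropyl ethers offer no acidic or strongly chelating site that could mislead the later lithiation.

Step 2
Reactants: 3 1-fluoro-3,5-di(propan-2-yloxy)benzene
Product: 4 2-bromo-1-fluoro-3,5-di(propan-2-yloxy)benzene
Conditions: NBS (1.0 equiv), MeCN, 0 °C → rt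
Reagents that add atoms: N-bromosuccinimide, O=C1CCC(=O)N1Br
Why: Electrophilic aromatic bromination prefers the carbon para to one alkoxy group and ortho to the other, and the two equivalent sites between F and O-i-Pr are far less crowded than the site between the two isopropoxy groups.

Step 3
Reactants: 4 2-bromo-1-fluoro-3,5-di(propan-2-yloxy)benzene; 5 3,5-dimethoxytoluene
Product: 8 2-fluoro-2',6'-dimethoxy-4'-methyl-4,6-di(propan-2-yloxy)biphenyl, via aryllithium 6 (not isolated), via arylzinc chloride 7 (not isolated)
Conditions: 5 (1.3 equiv), n-BuLi (1.3 equiv), THF, 0 °C → rt; ZnCl2 (1.4 equiv), 0 °C → rt; 4 (1.0 equiv), Pd2(dba)3 (1 mol %), RuPhos (4 mol %), THF, 70 °C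
Reagents that add atoms: none
Why: Directed ortho-lithiation between the two methoxy groups, transmetalation to zinc and Negishi coupling under a bulky dialkylbiarylphosphine ligand is an established way to hindered biaryls, the axis is made while C5 bears only the small fluorine, and the zinc reagent avoids the protodeboronation typical of 2,6-dialkoxyarylboronic acids.

Step 4
Reactants: 8 2-fluoro-2',6'-dimethoxy-4'-methyl-4,6-di(propan-2-yloxy)biphenyl
Product: 13 3-(2,6-dimethoxy-4-methylphenyl)-2-methyl-4,6-di(propan-2-yloxy)benzoic acid, via C4a-lithio fluoroarene 9 (not isolated), via C4a–C5 aryne 10 (not isolated), via C5-methyl C4a-lithio arene 11 (not isolated), via lithium carboxylate 12 (not isolated)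
Conditions: TMPH, n-BuLi, THF, 0 °C (LiTMP, 1.3 equiv); 8, −78 °C, 1 h; MeLi (5 equiv, Et2O), −78 → −10 °C; cannulate into CO2(s)/THF, −78 °C; 1 M HCl
Reagents that add atoms: methyllithium, [Li]C; carbon dioxide, O=C=O
Why: LiTMP takes the most acidic ring proton, C4a–H between F and O-i-Pr (C8–H lies between two bulky ethers and has no fluorine neighbour), to give 9, which loses LiF on warming and forms the C4a≡C5 aryne 10. The C8a oxygen polarises and distorts the strained triple bond so that C5 is its electrophilic end; MeLi, already present in excess when the aryne appears, adds there and leaves the carbanion of 11 at C4a, where the neighbouring oxygen stabilises it inductively and through Li–O contact. Inverse quench into excess CO2 converts 11 into carboxylate 12 and destroys surplus MeLi before it can attack the doubly ortho-substituted carboxylate. The closest known reaction type is carbometalation of 3-alkoxybenzynes generated from 3-haloaryl ethers followed by carboxylation, the established entry to 6-alkylsalicylic and resorcylic acids. No ring is closed and no stereocentre is formed, and because ring A is still symmetric the biaryl axis is not yet stereogenic. Three selectivities are needed: the site of lithiation (secured by fluorine), the regiochemistry of addition (secured by the C8a ether against the bulk of the orthogonal C6 aryl group, helped by the small size of MeLi), and MeLi outrunning the hindered amide, the aryllithiums and the ring A methoxy oxygens as nucleophile (secured by its excess and by dilution).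

Step 5
Reactants: 13 3-(2,6-dimethoxy-4-methylphenyl)-2-methyl-4,6-di(propan-2-yloxy)benzoic acid
Product: 14 methyl 3-(2,6-dimethoxy-4-methylphenyl)-2-methyl-4,6-di(propan-2-yloxy)benzoate
Conditions: MeI, K2CO3, DMF, rt
Reagents that add atoms: iodomethane, CI
Why: Carboxylate O-alkylation (SN2 on MeI) bypasses the shielded carbonyl carbon of the doubly ortho-substituted acid, blocks ipso-halodecarboxylation in the next step and installs the future C4 methoxy group.

Step 6
Reactants: 14 methyl 3-(2,6-dimethoxy-4-methylphenyl)-2-methyl-4,6-di(propan-2-yloxy)benzoate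
Product: 15 methyl 3-(3-iodo-2,6-dimethoxy-4-methylphenyl)-2-methyl-4,6-di(propan-2-yloxy)benzoate (racemic axis)
Conditions: NIS (1.05 equiv), TFA (0.2 equiv), MeCN, 0 °C → rt
Reagents that add atoms: N-iodosuccinimide, O=C1CCC(=O)N1I
Why: Acid-activated electrophilic iodination attacks ring A at the future C4a' (ortho to one methoxy, para to the other, both open sites being equivalent), whereas ring B is deactivated by its ester and its only C–H is walled in by two isopropoxy groups.

Step 7
Reactants: 15 methyl 3-(3-iodo-2,6-dimethoxy-4-methylphenyl)-2-methyl-4,6-di(propan-2-yloxy)benzoate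
Product: 17 methyl 3-[2,6-dimethoxy-3-(methoxycarbonyl)-4-methylphenyl]-2-methyl-4,6-di(propan-2-yloxy)benzoate (racemic axis), via arylmagnesium chloride 16 (not isolated)
Conditions: i-PrMgCl·LiCl (1.3 equiv), THF, −15 °C → rt; ClCO2Me (3 equiv), −40 °C → rt
Reagents that add atoms: methyl chloroformate, COC(=O)Cl
Why: Iodine–magnesium exchange with the LiCl-activated Grignard reagent, assisted by the ortho methoxy group, tolerates the doubly ortho-substituted ring B ester, and acylation of 16 by the chloroformate stops at the equally shielded new ester.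

Step 8
Reactants: 17 methyl 3-[2,6-dimethoxy-3-(methoxycarbonyl)-4-methylphenyl]-2-methyl-4,6-di(propan-2-yloxy)benzoate
Product: 18 methyl 4,6-dihydroxy-3-[2-hydroxy-6-methoxy-3-(methoxycarbonyl)-4-methylphenyl]-2-methylbenzoate (racemic axis)
Conditions: BCl3 (8 equiv, 1 M in CH2Cl2), CH2Cl2, −78 → 0 °C; ice, 1 M HCl
Reagents that add atoms: none
Why: In this Lewis-acid ether cleavage the secondary isopropyl aryl ethers ionise readily and the C8a' methyl ether is activated by six-membered chelation of boron to the adjacent ester carbonyl, while the unchelated C7' methyl ether and both methyl esters should persist at or below 0 °C, which also decides which ring A oxygen becomes O1'.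

Step 9
Reactants: 18 methyl 4,6-dihydroxy-3-[2-hydroxy-6-methoxy-3-(methoxycarbonyl)-4-methylphenyl]-2-methylbenzoate
Product: 19 methyl 4-(benzyloxy)-6-hydroxy-3-[2-hydroxy-6-methoxy-3-(methoxycarbonyl)-4-methylphenyl]-2-methylbenzoate (racemic axis)
Conditions: BnBr (1.05 equiv), K2CO3 (1.2 equiv), acetone, rt → 40 °C
Reagents that add atoms: benzyl bromide, BrCc1ccccc1
Why: Williamson benzylation with one equivalent of halide and a weak base selects the C7 hydroxyl, the only one not locked in a hydrogen bond to an ester carbonyl and the most acidic (para to the ester), as is routine for 2,4-dihydroxybenzoates.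

Step 10
Reactants: 19 methyl 4-(benzyloxy)-6-hydroxy-3-[2-hydroxy-6-methoxy-3-(methoxycarbonyl)-4-methylphenyl]-2-methylbenzoate
Product: 21 7-(benzyloxy)-4,4',7'-trimethoxy-5,5'-dimethyl-6,8'-bicoumarin (racemic axis), via bis(acyl ylide) 20 (not isolated)
Conditions: Ph3P=C=C=O (3 equiv), toluene, 110 °C
Reagents that add atoms: ketenylidenetriphenylphosphorane, O=C=C=P(c1ccccc1)(c1ccccc1)c1ccccc1
Why: Each free phenol adds to the cumulated ylide to give an aryl (triphenylphosphoranylidene)acetate (20), whose intramolecular Wittig olefination of the neighbouring ester carbonyl closes a six-membered lactone and keeps the ester methoxy group as the C4 enol ether, the known conversion of salicylate esters into 4-alkoxycoumarins run here on both halves at once.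

Step 11
Reactants: 21 7-(benzyloxy)-4,4',7'-trimethoxy-5,5'-dimethyl-6,8'-bicoumarin
Product: 22 7-hydroxy-4,4',7'-trimethoxy-5,5'-dimethyl-6,8'-bicoumarin (CNP0113839.0, racemic axis)
Conditions: H2 (1 atm), 10% Pd/C, EtOAc–MeOH, rt
Reagents that add atoms: none
Why: Catalytic hydrogenolysis cleaves only the benzylic C–O bond, since the trisubstituted, donor–acceptor-stabilised C3=C4 bonds of 4-methoxycoumarins are not reduced at 1 atm and room temperature.

Compound list
1 | 5-fluororesorcinol | Oc1cc(O)cc(F)c1 | starting material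
2 | 2-bromopropane | CC(C)Br | starting material
3 | 1-fluoro-3,5-di(propan-2-yloxy)benzene | CC(C)Oc1cc(F)cc(OC(C)C)c1 | intermediate
4 | 2-bromo-1-fluoro-3,5-di(propan-2-yloxy)benzene | CC(C)Oc1cc(F)c(Br)c(OC(C)C)c1 | intermediate
5 | 3,5-dimethoxytoluene | Cc1cc(OC)cc(OC)c1 | starting material
6 | (2,6-dimethoxy-4-methylphenyl)lithium | [Li]c1c(OC)cc(C)cc1OC | intermediate
7 | (2,6-dimethoxy-4-methylphenyl)zinc chloride | Cl[Zn]c1c(OC)cc(C)cc1OC | intermediate
8 | 2-fluoro-2',6'-dimethoxy-4'-methyl-4,6-di(propan-2-yloxy)biphenyl | Cc1cc(OC)c(c(OC)c1)-c1c(F)cc(OC(C)C)cc1OC(C)C | intermediate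
9 | 8 lithiated at the carbon between F and O-i-Pr (C4a) | Cc1cc(OC)c(c(OC)c1)-c1c(F)c([Li])c(OC(C)C)cc1OC(C)C | intermediate
10 | 3-(2,6-dimethoxy-4-methylphenyl)-4,6-di(propan-2-yloxy)benzyne (C4a≡C5 aryne) | Cc1cc(OC)c(c(OC)c1)C1=C(OC(C)C)C=C(OC(C)C)C#C1 | intermediate
11 | [3-(2,6-dimethoxy-4-methylphenyl)-2-methyl-4,6-di(propan-2-yloxy)phenyl]lithium | Cc1cc(OC)c(c(OC)c1)-c1c(C)c([Li])c(OC(C)C)cc1OC(C)C | intermediate
12 | lithium 3-(2,6-dimethoxy-4-methylphenyl)-2-methyl-4,6-di(propan-2-yloxy)benzoate | [Li+].Cc1cc(OC)c(c(OC)c1)-c1c(C)c(C([O-])=O)c(OC(C)C)cc1OC(C)C | intermediate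
13 | 3-(2,6-dimethoxy-4-methylphenyl)-2-methyl-4,6-di(propan-2-yloxy)benzoic acid | Cc1cc(OC)c(c(OC)c1)-c1c(C)c(C(=O)O)c(OC(C)C)cc1OC(C)C | intermediate
14 | methyl 3-(2,6-dimethoxy-4-methylphenyl)-2-methyl-4,6-di(propan-2-yloxy)benzoate | Cc1cc(OC)c(c(OC)c1)-c1c(C)c(C(=O)OC)c(OC(C)C)cc1OC(C)C | intermediate
15 | methyl 3-(3-iodo-2,6-dimethoxy-4-methylphenyl)-2-methyl-4,6-di(propan-2-yloxy)benzoate, racemic | COC(=O)c1c(C)c(-c2c(OC)cc(C)c(I)c2OC)c(OC(C)C)cc1OC(C)C | intermediate
16 | arylmagnesium chloride from 15 (Mg in place of I) | COC(=O)c1c(C)c(-c2c(OC)cc(C)c([Mg]Cl)c2OC)c(OC(C)C)cc1OC(C)C | intermediate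
17 | methyl 3-[2,6-dimethoxy-3-(methoxycarbonyl)-4-methylphenyl]-2-methyl-4,6-di(propan-2-yloxy)benzoate, racemic | COC(=O)c1c(C)c(-c2c(OC)cc(C)c(C(=O)OC)c2OC)c(OC(C)C)cc1OC(C)C | intermediate
18 | methyl 4,6-dihydroxy-3-[2-hydroxy-6-methoxy-3-(methoxycarbonyl)-4-methylphenyl]-2-methylbenzoate, racemic | COC(=O)c1c(C)c(-c2c(OC)cc(C)c(C(=O)OC)c2O)c(O)cc1O | intermediate
19 | methyl 4-(benzyloxy)-6-hydroxy-3-[2-hydroxy-6-methoxy-3-(methoxycarbonyl)-4-methylphenyl]-2-methylbenzoate, racemic | COC(=O)c1c(C)c(-c2c(OC)cc(C)c(C(=O)OC)c2O)c(OCc2ccccc2)cc1O | intermediate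
20 | bis[(triphenylphosphoranylidene)acetate] of 19 at the C8a and C8a' oxygens | COC(=O)c1c(C)c(-c2c(OC)cc(C)c(C(=O)OC)c2OC(=O)C=P(c2ccccc2)(c2ccccc2)c2ccccc2)c(OCc2ccccc2)cc1OC(=O)C=P(c1ccccc1)(c1ccccc1)c1ccccc1 | intermediate
21 | 7-(benzyloxy)-4,4',7'-trimethoxy-5,5'-dimethyl-6,8'-bicoumarin, racemic | COc1cc(C)c2c(OC)cc(=O)oc2c1-c1c(OCc3ccccc3)cc2oc(=O)cc(OC)c2c1C | intermediate
22 | 7-hydroxy-4,4',7'-trimethoxy-5,5'-dimethyl-6,8'-bicoumarin (CNP0113839.0), racemic | COc1cc(C)c2c(OC)cc(=O)oc2c1-c1c(O)cc2oc(=O)cc(OC)c2c1C | target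

Total step count: 11
Longest linear sequence: 11 steps (1 → 22); 5 enters in step 3 without steps of its own.

Steps most likely to fail

Step 4.
- Risk: the aryne may be captured by nucleophiles other than MeLi, namely the hindered amide, the aryllithiums, or a ring A methoxy oxygen attacking intramolecularly. Crowding beside C5 may also erode the regiocontrol of methyl addition.
- Fallback: it abandons the aryne and buys ring B with its methyl and ester carbons in place. It sets out from 5 (converted into 7 as in step 3) and comes back to the route at 14.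
- Sequence: methyl 2,4-dihydroxy-6-methylbenzoate F1 (commercial) is bis-alkylated with 2 (K2CO3, DMF, 80 °C) to methyl 2-methyl-4,6-di(propan-2-yloxy)benzoate F2. NBS in MeCN then brominates the carbon para to one ether and next to the methyl group, giving methyl 3-bromo-2-methyl-4,6-di(propan-2-yloxy)benzoate F3. Negishi coupling of F3 with 7 (Pd2(dba)3, RuPhos, THF–NMP, 100 °C) gives 14.
- Cost: the coupling now forms a fully tetra-ortho-substituted axis.

Step 10.
- Risk: the sequence may stall after O-acylation, because Wittig closure onto ester carbonyls flanked by a methyl group is slow. Only one half might then cyclise.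
- Fallback: it replaces the ylide chemistry by enolate chemistry. It sets out from 19 and comes back at 21.
- Sequence: acetylation of both phenols (Ac2O, pyridine, DMAP) gives the diacetate of 19 F4. Double intramolecular Claisen condensation of the acetate enolates onto the neighbouring esters (LiN(SiMe3)2, THF, −78 °C → rt) gives 7-(benzyloxy)-4,4'-dihydroxy-7'-methoxy-5,5'-dimethyl-6,8'-bicoumarin F5. O-methylation of both vinylogous acids (Me2SO4, K2CO3, acetone, reflux) gives 21.

Step 7.
- Risk: iodine–magnesium exchange may be slow at an electron-rich, doubly flanked carbon. The organomagnesium may also be protonated prematurely, so that iodine is lost without C–C bond formation.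
- Fallback: it installs the ring A carboxyl carbon by electrophilic substitution instead. It sets out from 14, bypasses 15 and 16, and comes back at 17.
- Sequence: Vilsmeier–Haack formylation (POCl3, DMF, 0 → 70 °C; aq NaOAc) gives methyl 3-(3-formyl-2,6-dimethoxy-4-methylphenyl)-2-methyl-4,6-di(propan-2-yloxy)benzoate F6. Pinnick oxidation (NaClO2, NaH2PO4, 2-methyl-2-butene, t-BuOH–H2O) gives 2,4-dimethoxy-3-[3-(methoxycarbonyl)-2-methyl-4,6-di(propan-2-yloxy)phenyl]-6-methylbenzoic acid F7. MeI/K2CO3 in DMF gives 17.

Further compounds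
F1 | step 4 | methyl 2,4-dihydroxy-6-methylbenzoate | COC(=O)c1c(C)cc(O)cc1O
F2 | step 4 | methyl 2-methyl-4,6-di(propan-2-yloxy)benzoate | COC(=O)c1c(C)cc(OC(C)C)cc1OC(C)C
F3 | step 4 | methyl 3-bromo-2-methyl-4,6-di(propan-2-yloxy)benzoate | COC(=O)c1c(C)c(Br)c(OC(C)C)cc1OC(C)C
F4 | step 10 | diacetate of 19 (acetates at the C8a and C8a' oxygens) | COC(=O)c1c(C)c(-c2c(OC)cc(C)c(C(=O)OC)c2OC(C)=O)c(OCc2ccccc2)cc1OC(C)=O
F5 | step 10 | 7-(benzyloxy)-4,4'-dihydroxy-7'-methoxy-5,5'-dimethyl-6,8'-bicoumarin | COc1cc(C)c2c(O)cc(=O)oc2c1-c1c(OCc3ccccc3)cc2oc(=O)cc(O)c2c1C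
F6 | step 7 | methyl 3-(3-formyl-2,6-dimethoxy-4-methylphenyl)-2-methyl-4,6-di(propan-2-yloxy)benzoate | COC(=O)c1c(C)c(-c2c(OC)cc(C)c(C=O)c2OC)c(OC(C)C)cc1OC(C)C
F7 | step 7 | 2,4-dimethoxy-3-[3-(methoxycarbonyl)-2-methyl-4,6-di(propan-2-yloxy)phenyl]-6-methylbenzoic acid | COC(=O)c1c(C)c(-c2c(OC)cc(C)c(C(=O)O)c2OC)c(OC(C)C)cc1OC(C)C
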